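Ring labels: ring A = 2-pyranone, ring B = dihydropyran, ring C = cycloheptane, ring D = cyclopentenone; ring C carbons are Ca (hemiketal C), Cb (CHOH), Cc (C=O), Cd (C–OH, C/D fusion), Ce (sp2, C/D fusion), Cf (CHCH3), Cg (CH, B/C fusion).
Retrosynthesis cuts, in this order: the acid-labile masks; ring D at Cd–C(CH3)2 (aldol) and Ce=CH (aldol condensation); ring B at Cg–CH2 and Ca–O (hetero-Diels–Alder of the pyranone quinone methide); last, ring C at Ca–Cg and Cd–Ce.
Enabling feature: Ca–Cb–Cc–Cd are four contiguous oxygen-bearing carbons, i.e. the four carbons of a squarate ester, and Ce–Cf(CH3)–Cg is a trimethylenemethane unit. With a temporary Ca–Cd bond (the cyclobutene) both ring C bonds form in one [3+2] annulation, and cutting Ca–Cd then expands the bicyclo[3.2.0]heptene to ring C at the final oxidation level.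
Forward order: ring C (steps 1–4, achiral), desymmetrisation (step 5), rings A/B attached in one three-component step (step 6), ring D (steps 7–9), unmasking (step 10).
Stereochemistry: Cf from enantiotopos-selective deprotonation by a chiral lithium amide; Cg from cycloaddition anti to the Cf methyl; Cd from a reversible ring-closing aldol; Ca and Cb from hemiketal and α-ketol equilibration in the last step.

Key step: step 2

Assumption: Ca (hemiketal) and Cb (α-ketol carbon) are configurationally labile, so the natural configuration at these two centres is taken to be the thermodynamic one; di-tert-butyl squarate and 4-hydroxy-5,6-dimethyl-2H-pyran-2-one are taken as purchasable.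

Step 1
Reactants: 1 2-(chloromethyl)-3-(trimethylsilyl)prop-1-ene
Product: 2 3-iodo-2-[(trimethylsilyl)methyl]prop-1-ene
Conditions: NaI, acetone, 25 °C, dark
Reagents that add atoms: sodium iodide, [Na+].[I-]
Why: Finkelstein halide exchange (SN2 at the primary allylic carbon) is driven by precipitation of NaCl from acetone and creates no stereocentre.

Step 2
Reactants: 2 3-iodo-2-[(trimethylsilyl)methyl]prop-1-ene; 3 di-tert-butyl squarate (3,4-di-tert-butoxycyclobut-3-ene-1,2-dione)
Product: 6 cis-6,7-di-tert-butoxy-3-methylidenebicyclo[3.2.0]hept-6-ene-1,5-diol (meso), via allyltin reagent 4 (not isolated), via stannyl ether 5 (not isolated)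
Conditions: SnF2, THF, 25 °C; pH 7 buffer
Reagents that add atoms: none
Why: Proposed new method: SnF2 inserts into the allylic C–I bond of 2 (divalent tin becomes tetravalent tin) to give allyltin 4, which allylates one carbonyl of 3 through a six-membered transition state (1,2-addition, the usual mode of organometallics with squarate esters), and the Lewis-acidic tin alkoxide 5 then chelates the neighbouring cyclobutenone carbonyl so that the pendant allylsilane adds to it in an intramolecular Hosomi–Sakurai reaction, fluoride from tin removing silicon as Me3SiF and leaving the exocyclic methylene on Cf. The closest known reaction type is the SnF2-mediated [3+2] annulation of this same bifunctional allyl iodide/allylsilane with 1,2-diketones to cis-4-methylenecyclopentane-1,2-diols; squarate esters have not been used as the dione partner. One ring is closed, the cyclopentane Ca–Cg–Cf–Ce–Cd, by a 5-exo-trig attack on the carbonyl in which the allylsilane π bond ends up inside the new ring. The two new stereocentres Ca and Cd (carbinol carbons of a meso product) are controlled by the strain of the bicyclo[3.2.0]heptene, which allows only the cis ring fusion, reinforced by the tin chelate that holds the second carbonyl on the face of the tether. The step needs 1,2- over 1,4-selectivity in the second addition (the alkoxy-bearing β-carbon is also within reach of a five-membered closure) and cyclisation over a second intermolecular allylation; chelate activation of the carbonyl, the tert-butoxy group shielding the deactivated vinylogous-ester β-carbon and the intramolecularity should secure both. The Ca–Cd bond of the cyclobutene is a temporary ring bond that is removed in step 4.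

Step 3
Reactants: 6 cis-6,7-di-tert-butoxy-3-methylidenebicyclo[3.2.0]hept-6-ene-1,5-diol
Product: 7 cis-6,7-di-tert-butoxy-3-methylbicyclo[3.2.0]hept-6-ene-1,5-diol
Conditions: H2 (1 atm), RhCl(PPh3)3 (5 mol%), benzene, 25 °C
Reagents that add atoms: none
Why: Homogeneous hydrogenation with RhCl(PPh3)3 should reduce only the unhindered 1,1-disubstituted exocyclic alkene and leave the tetrasubstituted dialkoxycyclobutene untouched, the face of hydrogen delivery being of no consequence because the methyl-bearing carbon (future Cf) is not stereogenic after step 4, and the reduction is placed here because the methylidene dione that step 4 would otherwise give is a tautomer of an aromatic hydroxytropone.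

Step 4
Reactants: 7 cis-6,7-di-tert-butoxy-3-methylbicyclo[3.2.0]hept-6-ene-1,5-diol
Product: 8 2,3-di-tert-butoxy-6-methylcyclohept-2-ene-1,4-dione
Conditions: Pb(OAc)4, pyridine, CH2Cl2, −20 to 0 °C
Reagents that add atoms: none
Why: Criegee glycol cleavage through a cyclic plumbate ester, which the cis-1,2-diol forms readily, should cut the temporary Ca–Cd bond with relief of cyclobutene strain and unveil ring C as an achiral ene-1,4-dione, pyridine buffering the acetic acid that would endanger the tert-butyl enol ethers; no stereocentre is formed.

Step 5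
Reactants: 8 2,3-di-tert-butoxy-6-methylcyclohept-2-ene-1,4-dione
Product: 9 (6S)-2,3-di-tert-butoxy-6-methyl-4-[(trimethylsilyl)oxy]cyclohepta-2,4-dien-1-one
Conditions: (R,R)-bis(1-phenylethyl)amine, n-BuLi, LiCl, Me3SiCl (in situ quench), THF, −100 to −78 °C
Reagents that add atoms: chlorotrimethylsilane, C[Si](C)(C)Cl
Why: Enantioselective deprotonation of a prochiral ketone by a C2-symmetric chiral lithium amide with internal silyl quench (asymmetric enol silane formation) should remove one of the two enantiotopic pseudo-axial α-hydrogens, each carbonyl having a single α-methylene so that regiochemistry is not an issue, which turns Cf into a stereocentre of (S) descriptor in 9 (R in the target); the antipodal amide serves if the sense of induction proves opposite.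

Step 6
Reactants: 9 (6S)-2,3-di-tert-butoxy-6-methyl-4-[(trimethylsilyl)oxy]cyclohepta-2,4-dien-1-one; 10 4-hydroxy-5,6-dimethyl-2H-pyran-2-one; 11 paraformaldehyde (formaldehyde)
Product: 13 ring A–B–C silyl ketal (Ca–OSiMe3; rings B/C cis-fused; Cf–CH3 trans to Cg–CH2; Cd ketone), via quinone methide 12 (not isolated)
Conditions: ethylenediammonium diacetate (10 mol%), 4 Å MS, MeCN, 60 °C; 10 and 11 in excess
Reagents that add atoms: none
Why: Domino Knoevenagel/inverse-electron-demand hetero-Diels–Alder reaction: 10 and formaldehyde give the 1-oxadiene 12 (replenished thermally from its reversible adduct with a second molecule of 10), which should add suprafacially to the electron-rich enol silane with its CH2 terminus on nucleophilic Cg and its ketone oxygen on Ca, approach anti to the neighbouring Cf methyl setting Cg (CH2 trans to CH3) and the suprafacial addition giving the cis B/C fusion at Ca.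

Step 7
Reactants: 14 3-methylbutan-2-one
Product: 15 3-methyl-2-oxobutanal
Conditions: SeO2, dioxane–H2O, reflux; distillation
Reagents that add atoms: selenium dioxide, O=[Se]=O
Why: Riley oxidation by SeO2 should convert the methyl group of the methyl ketone into the aldehyde (the methine side cannot reach the carbonyl level), giving the 2-oxoaldehyde, which is distilled and used fresh; no stereocentre.

Step 8
Reactants: 13 ring A–B–C silyl ketal; 15 3-methyl-2-oxobutanal
Product: 18 ring A–B–C ene-dione (Ce=CH–CO–CH(CH3)2; E/Z mixture), via lithium aldolate 16 (not isolated), via mesylate 17 (not isolated)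
Conditions: LiN(SiMe3)2, THF, −78 °C; 15; then MsCl; then DBU, −78 to 0 °C
Reagents that add atoms: none
Why: Directed aldol condensation: the Cd ketone has Ce as its only enolisable position, its lithium enolate should add to the more electrophilic aldehyde carbonyl of 15, and mesylation followed by E1cB elimination should give the ene-dione, whose alkene geometry and transient stereocentres do not matter because the isomers equilibrate in step 9.

Step 9
Reactants: 18 ring A–B–C ene-dione
Product: 19 ring A–B–C–D aldol product (Cd–OH; Ca–OSiMe3; Cb/Cc tert-butyl enol ethers)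
Conditions: KOtBu (0.2 equiv), t-BuOH–THF, 0 °C
Reagents that add atoms: none
Why: Intramolecular aldol addition of an ene-dione to a 4-hydroxycyclopent-2-enone (5-exo-trig, known for cis-ene-1,4-diones): the tertiary enolate of the isopropyl ketone should add to the Cd carbonyl once E/Z equilibration through the Cf-centred dienolate supplies the Z isomer, the quaternary C(CH3)2 excludes dehydration, and because the aldol is reversible the Cd configuration should settle with the ring D bond cis to the Cf methyl, both pseudo-equatorial on ring C, that is with the hydroxyl on the face of the Cg substituent as in the target.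

Step 10
Reactants: 19 ring A–B–C–D aldol product
Product: 21 CNP0525404.1 (target; Ca S, Cb R, Cd R, Cf R, Cg R), via enediol 20 (not isolated)
Conditions: TFA–CH2Cl2–H2O (20:75:5), anisole, 0 to 25 °C; then pH 7 buffer
Reagents that add atoms: none
Why: Acidolysis of the two tert-butyl enol ethers (loss of 2-methylpropene) and of the silyl ketal should release the Cb/Cc enediol 20, which tautomerises to the α-hydroxy ketone with the carbonyl at Cc (C-protonation at Cb puts the cation on Cc, remote from the doubly oxygenated Ca), while ring–chain tautomerism of the hemiketal should deliver the trans-fused B/C anomer with axial anomeric hydroxyl and enediol equilibration the natural configuration at Cb, these being the configurations assumed to be thermodynamic.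

Compound list
1 | 2-(chloromethyl)-3-(trimethylsilyl)prop-1-ene | C=C(CCl)C[Si](C)(C)C | starting material
2 | 3-iodo-2-[(trimethylsilyl)methyl]prop-1-ene | C=C(CI)C[Si](C)(C)C | intermediate
3 | di-tert-butyl squarate (3,4-di-tert-butoxycyclobut-3-ene-1,2-dione) | CC(C)(C)OC1=C(OC(C)(C)C)C(=O)C1=O | starting material
4 | difluoro(iodo){2-[(trimethylsilyl)methyl]prop-2-en-1-yl}stannane (allyltin reagent, tetravalent tin; not isolated) | C=C(C[Sn](F)(F)I)C[Si](C)(C)C | intermediate
5 | difluoro(iodo)stannyl ether of 2,3-di-tert-butoxy-4-hydroxy-4-{2-[(trimethylsilyl)methyl]prop-2-en-1-yl}cyclobut-2-en-1-one (racemic; not isolated) | CC(C)(C)OC1=C(OC(C)(C)C)C(CC(=C)C[Si](C)(C)C)(O[Sn](F)(F)I)C1=O | intermediate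
6 | cis-6,7-di-tert-butoxy-3-methylidenebicyclo[3.2.0]hept-6-ene-1,5-diol (meso) | C=C1C[C@@]2(O)C(OC(C)(C)C)=C(OC(C)(C)C)[C@@]2(O)C1 | intermediate
7 | cis-6,7-di-tert-butoxy-3-methylbicyclo[3.2.0]hept-6-ene-1,5-diol (meso; methyl drawn anti to the hydroxyls, of no consequence) | C[C@H]1C[C@@]2(O)C(OC(C)(C)C)=C(OC(C)(C)C)[C@@]2(O)C1 | intermediate
8 | 2,3-di-tert-butoxy-6-methylcyclohept-2-ene-1,4-dione (achiral) | CC1CC(=O)C(OC(C)(C)C)=C(OC(C)(C)C)C(=O)C1 | intermediate
9 | (6S)-2,3-di-tert-butoxy-6-methyl-4-[(trimethylsilyl)oxy]cyclohepta-2,4-dien-1-one | C[C@H]1CC(=O)C(OC(C)(C)C)=C(OC(C)(C)C)C(O[Si](C)(C)C)=C1 | intermediate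
10 | 4-hydroxy-5,6-dimethyl-2H-pyran-2-one | Cc1oc(=O)cc(O)c1C | starting material
11 | paraformaldehyde (source of formaldehyde) | C=O | starting material
12 | 5,6-dimethyl-3-methylidene-2H-pyran-2,4(3H)-dione (quinone methide; not isolated) | C=C1C(=O)OC(C)=C(C)C1=O | intermediate
13 | ring A–B–C silyl ketal: Ca carries OSiMe3 and the ring B oxygen, Cb and Cc are tert-butyl enol ethers, Cd is a ketone, Ce is CH2, rings B/C cis-fused, Cf–CH3 trans to Cg–CH2 | Cc1oc(=O)c2c(c1C)O[C@@]1(O[Si](C)(C)C)C(OC(C)(C)C)=C(OC(C)(C)C)C(=O)C[C@H](C)[C@H]1C2 | intermediate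
14 | 3-methylbutan-2-one | CC(C)C(C)=O | starting material
15 | 3-methyl-2-oxobutanal | CC(C)C(=O)C=O | intermediate
16 | lithium aldolate: 13 with Ce bearing CH(OLi)–CO–CH(CH3)2 (epimer mixture at Ce and the carbinol carbon; not isolated) | Cc1oc(=O)c2c(c1C)O[C@@]1(O[Si](C)(C)C)C(OC(C)(C)C)=C(OC(C)(C)C)C(=O)C(C(O[Li])C(=O)C(C)C)[C@H](C)[C@H]1C2 | intermediate
17 | mesylate of the aldol adduct (not isolated) | Cc1oc(=O)c2c(c1C)O[C@@]1(O[Si](C)(C)C)C(OC(C)(C)C)=C(OC(C)(C)C)C(=O)C(C(OS(C)(=O)=O)C(=O)C(C)C)[C@H](C)[C@H]1C2 | intermediate
18 | ring A–B–C ene-dione: 13 with Ce=CH–CO–CH(CH3)2 (E/Z mixture) | Cc1oc(=O)c2c(c1C)O[C@@]1(O[Si](C)(C)C)C(OC(C)(C)C)=C(OC(C)(C)C)C(=O)C(=CC(=O)C(C)C)[C@H](C)[C@H]1C2 | intermediate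
19 | ring A–B–C–D aldol product: ring D closed, Cd–OH on the face of the Cg–CH2 group, Ca–OSiMe3, Cb/Cc tert-butyl enol ethers | Cc1oc(=O)c2c(c1C)O[C@@]1(O[Si](C)(C)C)C(OC(C)(C)C)=C(OC(C)(C)C)[C@@]3(O)C(=CC(=O)C3(C)C)[C@H](C)[C@H]1C2 | intermediate
20 | Cb/Cc enediol with free cis-fused hemiketal (not isolated) | Cc1oc(=O)c2c(c1C)O[C@@]1(O)C(O)=C(O)[C@@]3(O)C(=CC(=O)C3(C)C)[C@H](C)[C@H]1C2 | intermediate
21 | CNP0525404.1 (Ca S, Cb R, Cd R, Cf R, Cg R) | Cc1oc(=O)c2c(c1C)O[C@]1(O)[C@H](O)C(=O)[C@@]3(O)C(=CC(=O)C3(C)C)[C@H](C)[C@H]1C2 | target

Total steps: 10. Longest linear sequence: 9 steps (steps 1–6 and 8–10; step 7 is a one-step side branch).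

Steps most likely to fail

Step 2 (proposed new method). What may go wrong: closure of the allylsilane onto the alkoxy-bearing ring carbon (conjugate mode) instead of the carbonyl, stalling after the first allylation, or acid-induced ionisation and ring opening of the hydroxycyclobutenone. Fallback with known chemistry, setting out from 1 and 3: the two carbonyl additions are separated. Chloride 1 is converted with Mg in THF into {2-[(trimethylsilyl)methyl]prop-2-en-1-yl}magnesium chloride F1, which is added to 3 at −78 °C (the established 1,2-addition of organomagnesium reagents to squarate esters). This gives, after neutral work-up, the isolable 2,3-di-tert-butoxy-4-hydroxy-4-{2-[(trimethylsilyl)methyl]prop-2-en-1-yl}cyclobut-2-en-1-one F2. The five-membered ring is then closed by fluoride-triggered intramolecular allylsilane addition to the remaining ketone (Bu4NF, 4 Å MS, THF, 0 °C), which comes back to the route at 6.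

Step 9. What may go wrong: an unfavourable position of the aldol equilibrium (the Cd carbonyl is deactivated by the Cb alkoxy group), poor facial selectivity at Cd, or loss of the silyl ketal under alkoxide. Fallback, setting out from 18: the order of ring closure and unmasking is inverted. Treatment of 18 with TFA–CH2Cl2–H2O as in step 10 removes the tert-butyl and silyl groups and gives the deprotected seco ene-dione (rings A–B–C hemiketal with Cb/Cc enediol, Cd ketone and the Ce=CH–CO–CH(CH3)2 side chain) F3. In F3 the Cd carbonyl belongs to a 1,2-dicarbonyl/reductone array and is a far better aldol acceptor. The ring-closing aldol is then run under thermodynamic control in the free series (pH 7 phosphate buffer–MeCN, or prolonged standing in the acidic medium), which comes back to the route at 21.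

Step 5. What may go wrong: insufficient discrimination between the two enantiotopic α-methylene groups (low enantiomeric purity), or partial hydrolysis of the enol silane on isolation. Fallback, setting out from 8: asymmetric induction is replaced by resolution. Deprotonation with LiN(iPr)2 and in situ Me3SiCl gives racemic 2,3-di-tert-butoxy-6-methyl-4-[(trimethylsilyl)oxy]cyclohepta-2,4-dien-1-one F4, which is carried through the conditions of step 6 to the racemic silyl ketal. Preparative chromatography on a chiral stationary phase removes the mirror-image silyl ketal F5, and the route is rejoined at 13.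

Further compounds
F1 | step 2 | {2-[(trimethylsilyl)methyl]prop-2-en-1-yl}magnesium chloride | C=C(C[Mg]Cl)C[Si](C)(C)C
F2 | step 2 | 2,3-di-tert-butoxy-4-hydroxy-4-{2-[(trimethylsilyl)methyl]prop-2-en-1-yl}cyclobut-2-en-1-one (racemic) | CC(C)(C)OC1=C(OC(C)(C)C)C(O)(CC(=C)C[Si](C)(C)C)C1=O
F3 | step 9 | deprotected seco ene-dione (rings A–B–C hemiketal, Cb/Cc enediol, Cd ketone, Ce=CH–CO–CH(CH3)2) | Cc1oc(=O)c2c(c1C)O[C@]1(O)C(O)=C(O)C(=O)C(=CC(=O)C(C)C)[C@H](C)[C@H]1C2
F4 | step 5 | racemic 2,3-di-tert-butoxy-6-methyl-4-[(trimethylsilyl)oxy]cyclohepta-2,4-dien-1-one | CC1CC(=O)C(OC(C)(C)C)=C(OC(C)(C)C)C(O[Si](C)(C)C)=C1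
F5 | step 5 | mirror image of silyl ketal 13 | Cc1oc(=O)c2c(c1C)O[C@]1(O[Si](C)(C)C)C(OC(C)(C)C)=C(OC(C)(C)C)C(=O)C[C@@H](C)[C@@H]1C2
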